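| flask | G | D | X | remark | time |
|---|---|---|---|---|---|
| gamma | 0.13 M | 2.5 equiv | 4 equiv | run made earlier |  |
| eta | 0.30 M | 2.5 equiv | 4 equiv | run made earlier |  |
| alpha | 0.20 M | 5 equiv | 4 equiv | run made earlier |  |
| Saturday's | 0.20 M | 2.50 equiv | 4.00 equiv |  | 6.0 min |
| Sunday's | 0.20 M | 2.50 equiv | 4.00 equiv |  | 8.0 min |

| run | time / min | L / % | J / % | Q / % | G / % | E / % |
|---|---|---|---|---|---|---|
| gamma | 0.833 | 12.1 | 3.7 | 0.4 | 60.1 | 16.0 |
| gamma | 2.50 | 25.3 | 9.6 | 2.4 | 22.1 | 38.0 |
| gamma | 5.00 | 28.2 | 11.9 | 6.4 | 5.1 | 48.8 |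
| gamma | 8.00 | 25.3 | 12.1 | 10.7 | 1.0 | 50.8 |
| eta | 0.500 | 10.2 | 3.5 | 0.2 | 74.5 | 6.7 |
| eta | 1.33 | 24.2 | 9.5 | 2.1 | 44.8 | 16.3 |
| eta | 3.00 | 33.0 | 14.4 | 8.3 | 16.9 | 26.3 |
| eta | 8.00 | 24.8 | 17.0 | 24.9 | 0.6 | 32.0 |
| alpha | 0.833 | 20.5 | 3.5 | 1.7 | 60.2 | 10.0 |
| alpha | 2.50 | 36.3 | 7.7 | 11.0 | 22.6 | 20.9 |
| alpha | 5.00 | 32.6 | 10.4 | 25.7 | 4.8 | 25.9 |
| alpha | 8.00 | 22.1 | 10.3 | 38.5 | 1.1 | 27.8 |

(each reading ± 0.3 percentage points)

- which of these there is most of at the end, counted by the G in it, Saturday's (J / L / E / Q)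
- which of these there is most of at the end, counted by the G in it, Sunday's (J / L / E / Q)
- how much there is at the end of the one of these that leads, in percent of the G charged: Saturday's
- how much there is at the end of the one of these that leads, in percent of the G charged: Sunday's

Start with the easy count. In the gamma run G fell to 22.1% by 2.50 min, so its half-life reads 1.15 min, and the alpha run, with a different charge, shows 22.6% at that time. Saturday's 6.0 min is then 5.23 half-lives and Sunday's 8.0 min is 6.97, leaving 2.67% and 0.798% of G.

Now turn the question round: what must be true for E to lose the lead? At its last reading the gamma run holds, per unit of E, 0.709 of L with Q and 0.238 of J. These are odds against E, a selectivity factor. Z goes to E without a partner while the other paths take D or X, so at fixed equivalents I scale the odds with the G charged; the eta run reads 2.08 in total, and this scaling gives 2.19.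

The new flasks are charged 1.54 times as strongly as the gamma run, so I reckon L with Q at 1.09 of E and J at 0.367. On that reckoning E is overtaken if L or Q holds 91.7% of that pair or more. In the gamma run, at the two readings that span the new flasks' times, L held 81.5% of the pair at 5.00 min and 70.3% at 8.00 min, and Q held 29.7% at 8.00 min.

So I carry E's share of the G turned over, 40.7%, which gives me 39.6% and 40.4%. The forecast also names E, “E leads in both runs”, at 41.3% and 42.4%, higher than my figures .

Saturday's flask ends with E leading at 39.6% and Sunday's with E at 40.6%.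

    G → Z (k = 0.0100 s⁻¹)
    D + Z → L (k = 0.114 M⁻¹ s⁻¹)
    X + Z → J (k = 0.0230 M⁻¹ s⁻¹)
    Z → E (k = 0.0480 s⁻¹)
    D + L → Q (k = 0.00329 M⁻¹ s⁻¹)

With 2.7% of G left on Saturday's, E's share of the G turned over there is 40.7%, against the 40.7% carried. On Saturday's, L's half-life by the step from D and L to Q alone, the other concentrations as charged, is 7.0 min, longer than the 1.15 min read for G in the gamma run, and that flask holds 29.8% of L and 12.7% of Q. For a flask like Sunday's with 6.20 equiv of D, the carried share, with the odds of L and Q scaled by the D charged, gives 24.4% of E; that flask holds 24.1%, and Q leads it at 47.5%.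

The data were computed with made-up constants; scatter was added.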